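**Retrosynthetic overview**

1. The plan rests on ring A of target 21, the central benzene: C1 carries the butanoyl group and lies between the C–OH carbons C2 and C6, C4 carries the third OH, and C3 and C5 carry the CH2 links to the two outer butanoyl-filicinic acid rings. Ring A is made last by [4+2] addition of a 1,3-bis(silyloxy)cyclohexa-1,3-diene (C2–C5 of ring A, both outer rings already attached) to 1-methoxyhex-1-yn-3-one (C1 and C6), forming C1–C2 and C5–C6; the two-carbon bridge of the bicyclo[2.2.2]octadiene then leaves by cycloreversion.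
2. Two features of precursor and dienophile are chosen to keep the key step clean. The bridge carries a gem-dimethyl group (from 4,4-dimethylcyclohexane-1,3-dione), so the dione can enolise only toward the arm-bearing carbon; a CH2–CH2 bridge would also allow enolisation to the other side, and that diene would expel one arm with the bridge. The bridge therefore leaves as 2-methylpropene. The ynol ether is methyl, because an ethyl ynol ether can lose ethylene by a retro-ene reaction to a ketene at the temperature the cycloaddition needs.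
3. The diene comes from the dione by alkylation at C6 (dianion) and at C2 (soft enolate) with the bromomethyl bis(O-methyl) outer ring 6, then exhaustive silylation.
4. The outer rings exist before ring A: phloroglucinol is C-acylated, dearomatised by C-trimethylation, O-methylated and brominated at the ring methyl to give 6.
5. After ring A is formed, aqueous acid hydrolyses the four enol methyl ethers and BCl3 cleaves the aryl methyl ether ortho to the ketone.

Key step: step 10

Remark on the chemistry: the two enol methyl ethers of each outer ring are drawn as the 2,6-dimethoxy-4-oxo isomer, and a positional isomer would converge at step 11; compounds 9, 10 and 17 are racemic, their stereocentres vanish, and the target has none.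

**Route**

Step 1
Reactants: 1 phloroglucinol; 2 butanoyl chloride
Product: 3 1-(2,4,6-trihydroxyphenyl)butan-1-one
Conditions: AlCl3 (4 equiv), PhNO2–CH2Cl2, 0 to 45 °C; then ice, 2 M HCl
Reagents that add atoms: none
Why: Friedel–Crafts C-acylation of the very electron-rich triol; the first acyl group deactivates the ring, so mono-acylation should prevail.

Step 2
Reactants: 3 1-(2,4,6-trihydroxyphenyl)butan-1-one
Product: 4 2-butanoyl-3,5-dihydroxy-4,4,6-trimethylcyclohexa-2,5-dien-1-one
Conditions: NaOMe (4 equiv), MeI (3.1 equiv), MeOH, 0 °C to rt; then 1 M HCl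
Reagents that add atoms: iodomethane, CI
Why: Base-mediated dearomative C-methylation of the acylphloroglucinol enolate; every order of the three methylations converges on the gem-dimethyl plus ring-methyl pattern of 4, and the stoichiometry limits the tetramethyl by-product.

Step 3
Reactants: 4 2-butanoyl-3,5-dihydroxy-4,4,6-trimethylcyclohexa-2,5-dien-1-one
Product: 5 2-butanoyl-3,5-dimethoxy-4,6,6-trimethylcyclohexa-2,4-dien-1-one
Conditions: Me2SO4 (2.5 equiv), K2CO3 (3 equiv), acetone, reflux
Reagents that add atoms: dimethyl sulfate, COS(=O)(=O)OC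
Why: O-alkylation of the two acidic enols (vinylogous acid and β-triketone) with a hard methylating agent under weak base, which removes every acidic proton of the outer ring.

Step 4
Reactants: 5 2-butanoyl-3,5-dimethoxy-4,6,6-trimethylcyclohexa-2,4-dien-1-one
Product: 6 4-(bromomethyl)-2-butanoyl-3,5-dimethoxy-6,6-dimethylcyclohexa-2,4-dien-1-one
Conditions: NBS (1.05 equiv), AIBN (5 mol %), PhCF3, 80 °C; filtered and used without chromatography
Reagents that add atoms: N-bromosuccinimide, O=C1CCC(=O)N1Br
Why: Wohl–Ziegler radical bromination; the ring methyl carries the only allylic C–H bonds of 5, so hydrogen abstraction should be selective for it.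

Step 5
Reactants: 7 4,4-dimethylcyclohexane-1,3-dione; 6 4-(bromomethyl)-2-butanoyl-3,5-dimethoxy-6,6-dimethylcyclohexa-2,4-dien-1-one
Product: 9 6-[(5-butanoyl-2,6-dimethoxy-3,3-dimethyl-4-oxocyclohexa-1,5-dien-1-yl)methyl]-4,4-dimethylcyclohexane-1,3-dione, via dilithium dienediolate 8 (not isolated)
Conditions: LiN(i-Pr)2 (2.2 equiv), THF–DMPU, −78 to 0 °C; then 6 (1.0 equiv), −78 to −30 °C; cold 1 M HCl
Reagents that add atoms: none
Why: γ-Alkylation of a β-diketone dianion: the second deprotonation can only occur at C6 because C4 is quaternary, and the dianion reacts at this more basic carbon by SN2 displacement of the allylic bromide.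

Step 6
Reactants: 9 6-[(5-butanoyl-2,6-dimethoxy-3,3-dimethyl-4-oxocyclohexa-1,5-dien-1-yl)methyl]-4,4-dimethylcyclohexane-1,3-dione; 6 4-(bromomethyl)-2-butanoyl-3,5-dimethoxy-6,6-dimethylcyclohexa-2,4-dien-1-one
Product: 10 3-hydroxy-4,4-dimethyl-2,6-bis[(5-butanoyl-2,6-dimethoxy-3,3-dimethyl-4-oxocyclohexa-1,5-dien-1-yl)methyl]cyclohex-2-en-1-one
Conditions: 6 (1.05 equiv), Pd(PPh3)4 (5 mol %), K2CO3 (1.5 equiv), THF, rt
Reagents that add atoms: none
Why: Tsuji–Trost-type allylic alkylation of the soft 1,3-dione enolate at C2; zerovalent palladium ionises the allylic bromide, and any O-alkylated enol ether, to an allyl complex that is attacked at its unsubstituted CH2 end, which should funnel the material to the C-alkylated dione.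

Step 7
Reactants: 10 3-hydroxy-4,4-dimethyl-2,6-bis[(5-butanoyl-2,6-dimethoxy-3,3-dimethyl-4-oxocyclohexa-1,5-dien-1-yl)methyl]cyclohex-2-en-1-one
Product: 11 6,6-dimethyl-1,3-bis(trimethylsilyloxy)-2,4-bis({2,6-dimethoxy-3,3-dimethyl-4-oxo-5-[(Z)-1-(trimethylsilyloxy)but-1-en-1-yl]cyclohexa-1,5-dien-1-yl}methyl)cyclohexa-1,3-diene
Conditions: Me3SiOSO2CF3 (5 equiv), Et3N (7 equiv), Et2O, 0 °C to rt; pentane, filtration under argon; used crude
Reagents that add atoms: trimethylsilyl trifluoromethanesulfonate, C[Si](C)(C)OS(=O)(=O)C(F)(F)F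
Why: Soft enolisation with silyl triflate and amine: the second ring enolisation can only go to the arm-bearing C–H because the other α-carbon is quaternary, so a single 1,3-bis(silyloxy)diene should form; the two butanoyl ketones enolise at a similar rate and are driven to their silyl enol ethers on purpose with excess reagent (geometry without consequence), to be released in the work-up of step 10.

Step 8
Reactants: 2 butanoyl chloride
Product: 12 N-methoxy-N-methylbutanamide
Conditions: MeNHOMe·HCl (1.1 equiv), Et3N (2.2 equiv), CH2Cl2, 0 °C to rt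
Reagents that add atoms: N,O-dimethylhydroxylamine hydrochloride, CNOC.Cl
Why: Amide formation from the acid chloride gives the N-methoxy-N-methyl amide, which stops an organolithium addition at the ketone stage.

Step 9
Reactants: 13 2-chloro-1,1-dimethoxyethane; 12 N-methoxy-N-methylbutanamide
Product: 16 1-methoxyhex-1-yn-3-one, via lithium methoxyacetylide 14 (not isolated), via lithium hemiaminal chelate 15 (not isolated)
Conditions: LiNEt2 (3.05 equiv), THF, −78 to 0 °C; then 12, −78 °C; cold sat. aq. NH4Cl; used promptly
Reagents that add atoms: none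
Why: Two base-induced eliminations (methanol, then HCl) and a deprotonation turn the chloroacetal into the lithium alkoxyacetylide, which adds once to the amide (Weinreb ketone synthesis) because the chelated adduct 15 survives until the buffered quench.

Step 10
Reactants: 11 6,6-dimethyl-1,3-bis(trimethylsilyloxy)-2,4-bis({2,6-dimethoxy-3,3-dimethyl-4-oxo-5-[(Z)-1-(trimethylsilyloxy)but-1-en-1-yl]cyclohexa-1,5-dien-1-yl}methyl)cyclohexa-1,3-diene; 16 1-methoxyhex-1-yn-3-one
Product: 19 1-{2,4-dihydroxy-6-methoxy-3,5-bis[(5-butanoyl-2,6-dimethoxy-3,3-dimethyl-4-oxocyclohexa-1,5-dien-1-yl)methyl]phenyl}butan-1-one, via bicyclooctadiene cycloadduct 17 (not isolated), via tetrakis(silyl) arene 18 (not isolated)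
Conditions: 16 (3 equiv), o-xylene, sealed tube, 130 °C then 165 °C; then 0.5 M HCl, THF, 0 °C
Reagents that add atoms: none
Why: Normal-demand [4+2] cycloaddition of the ring-locked s-cis bis(silyloxy)diene of 11 across the triple bond of 16 gives the bicyclo[2.2.2]octa-2,5-diene 17, which on further heating loses its CMe2–CH2 bridge as 2-methylpropene by retro-Diels–Alder reaction, driven by aromatisation, to give 18; cold dilute acid then removes the four silyl groups. The closest known reaction type is the Alder–Rickert benzannulation of 1,3-dioxygenated cyclohexa-1,3-dienes with acylalkynes, including gem-dimethyl dienes that expel 2-methylpropene. Ring A is closed by this intermolecular cycloaddition, which forms C1–C2 (acyl carbon to the silyloxy terminus) and C5–C6 (arm-bearing terminus to the methoxy carbon), and the cycloreversion then cuts the two bridge bonds. The two bridgehead stereocentres of 17 are fixed relative to each other by the bicycle, form as a racemate and disappear on aromatisation, so no stereocontrol is needed. Regiochemistry is set by polarity: the arm-bearing terminus is the nucleophilic end of the 1,3-dioxygenated diene and joins the methoxy-bearing β-carbon of the push–pull ynone, which places the butanoyl group between two oxygens. Site selectivity for the central diene rests on its being the only ring-locked s-cis diene with two donor oxygens, whereas the outer dienone rings are fully substituted and acceptor-bearing and their side-chain silyl enol ethers cannot reach a planar s-cis diene; the quaternary bridge carbon also excludes a [1,5]-hydrogen shift from that carbon, and the methyl ynol ether has no β-hydrogen and cannot fragment to a ketene.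

Step 11
Reactants: 19 1-{2,4-dihydroxy-6-methoxy-3,5-bis[(5-butanoyl-2,6-dimethoxy-3,3-dimethyl-4-oxocyclohexa-1,5-dien-1-yl)methyl]phenyl}butan-1-one
Product: 20 1-{2,4-dihydroxy-6-methoxy-3,5-bis[(5-butanoyl-2,6-dihydroxy-3,3-dimethyl-4-oxocyclohexa-1,5-dien-1-yl)methyl]phenyl}butan-1-one
Conditions: 2 M HCl, 1,4-dioxane, 60 °C
Reagents that add atoms: water, O
Why: Acid-catalysed hydrolysis of the four vinylogous methyl esters by conjugate addition of water and loss of methanol; the aryl methyl ether and the ketones are inert to aqueous acid, and excess water disfavours dehydrative pyran closure across the CH2 bridges.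

Step 12
Reactants: 20 1-{2,4-dihydroxy-6-methoxy-3,5-bis[(5-butanoyl-2,6-dihydroxy-3,3-dimethyl-4-oxocyclohexa-1,5-dien-1-yl)methyl]phenyl}butan-1-one
Product: 21 target CNP0086314.0
Conditions: BCl3 (8 equiv), CH2Cl2, −78 to 0 °C; then MeOH, H2O
Reagents that add atoms: none
Why: Chelation-assisted ether cleavage: BCl3 binds the butanoyl carbonyl and the ortho methoxy oxygen, chloride removes the methyl group, and hydrolysis of the borate esters on work-up frees the third phenol of ring A.

**Compound list**

1 | phloroglucinol (benzene-1,3,5-triol) | Oc1cc(O)cc(O)c1 | starting material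
2 | butanoyl chloride | CCCC(=O)Cl | starting material
3 | 1-(2,4,6-trihydroxyphenyl)butan-1-one | CCCC(=O)c1c(O)cc(O)cc1O | intermediate
4 | 2-butanoyl-3,5-dihydroxy-4,4,6-trimethylcyclohexa-2,5-dien-1-one | CCCC(=O)C1=C(O)C(C)(C)C(O)=C(C)C1=O | intermediate
5 | 2-butanoyl-3,5-dimethoxy-4,6,6-trimethylcyclohexa-2,4-dien-1-one | CCCC(=O)C1=C(OC)C(C)=C(OC)C(C)(C)C1=O | intermediate
6 | 4-(bromomethyl)-2-butanoyl-3,5-dimethoxy-6,6-dimethylcyclohexa-2,4-dien-1-one | CCCC(=O)C1=C(OC)C(CBr)=C(OC)C(C)(C)C1=O | intermediate
7 | 4,4-dimethylcyclohexane-1,3-dione | CC1(C)CCC(=O)CC1=O | starting material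
8 | dilithium 6,6-dimethylcyclohexa-1,3-diene-1,3-diolate (dianion of 7; not isolated) | [Li]OC1=CC(O[Li])=CCC1(C)C | intermediate
9 | 6-[(5-butanoyl-2,6-dimethoxy-3,3-dimethyl-4-oxocyclohexa-1,5-dien-1-yl)methyl]-4,4-dimethylcyclohexane-1,3-dione (racemic) | CC1(C)CC(CC2=C(OC)C(C)(C)C(=O)C(C(=O)CCC)=C2OC)C(=O)CC1=O | intermediate
10 | 3-hydroxy-4,4-dimethyl-2,6-bis[(5-butanoyl-2,6-dimethoxy-3,3-dimethyl-4-oxocyclohexa-1,5-dien-1-yl)methyl]cyclohex-2-en-1-one (enol form of the 2,6-disubstituted dione; racemic) | CC1(C)CC(CC2=C(OC)C(C)(C)C(=O)C(C(=O)CCC)=C2OC)C(=O)C(CC3=C(OC)C(C)(C)C(=O)C(C(=O)CCC)=C3OC)=C1O | intermediate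
11 | 6,6-dimethyl-1,3-bis(trimethylsilyloxy)-2,4-bis({2,6-dimethoxy-3,3-dimethyl-4-oxo-5-[(Z)-1-(trimethylsilyloxy)but-1-en-1-yl]cyclohexa-1,5-dien-1-yl}methyl)cyclohexa-1,3-diene | C[Si](C)(C)OC1=C(CC2=C(OC)C(C)(C)C(=O)C(/C(O[Si](C)(C)C)=C/CC)=C2OC)C(O[Si](C)(C)C)=C(CC3=C(OC)C(C)(C)C(=O)C(/C(O[Si](C)(C)C)=C/CC)=C3OC)CC1(C)C | intermediate
12 | N-methoxy-N-methylbutanamide | CCCC(=O)N(C)OC | intermediate
13 | 2-chloro-1,1-dimethoxyethane | COC(CCl)OC | starting material
14 | lithium methoxyacetylide (not isolated) | [Li]C#COC | intermediate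
15 | lithium 1-[methoxy(methyl)amino]-1-(methoxyethynyl)butan-1-olate (not isolated) | CCCC(O[Li])(C#COC)N(C)OC | intermediate
16 | 1-methoxyhex-1-yn-3-one | CCCC(=O)C#COC | intermediate
17 | 6-butanoyl-5-methoxy-7,7-dimethyl-1,3-bis(trimethylsilyloxy)-2,4-bis({2,6-dimethoxy-3,3-dimethyl-4-oxo-5-[(Z)-1-(trimethylsilyloxy)but-1-en-1-yl]cyclohexa-1,5-dien-1-yl}methyl)bicyclo[2.2.2]octa-2,5-diene (racemic; not isolated) | C[Si](C)(C)OC12C(C)(C)CC(CC3=C(OC)C(C)(C)C(=O)C(/C(O[Si](C)(C)C)=C/CC)=C3OC)(C(OC)=C1C(=O)CCC)C(O[Si](C)(C)C)=C2CC4=C(OC)C(C)(C)C(=O)C(/C(O[Si](C)(C)C)=C/CC)=C4OC | intermediate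
18 | 1-{6-methoxy-2,4-bis(trimethylsilyloxy)-3,5-bis({2,6-dimethoxy-3,3-dimethyl-4-oxo-5-[(Z)-1-(trimethylsilyloxy)but-1-en-1-yl]cyclohexa-1,5-dien-1-yl}methyl)phenyl}butan-1-one (not isolated) | CCCC(=O)c1c(O[Si](C)(C)C)c(CC2=C(OC)C(C)(C)C(=O)C(/C(O[Si](C)(C)C)=C/CC)=C2OC)c(O[Si](C)(C)C)c(CC3=C(OC)C(C)(C)C(=O)C(/C(O[Si](C)(C)C)=C/CC)=C3OC)c1OC | intermediate
19 | 1-{2,4-dihydroxy-6-methoxy-3,5-bis[(5-butanoyl-2,6-dimethoxy-3,3-dimethyl-4-oxocyclohexa-1,5-dien-1-yl)methyl]phenyl}butan-1-one | CCCC(=O)c1c(O)c(CC2=C(OC)C(C)(C)C(=O)C(C(=O)CCC)=C2OC)c(O)c(CC3=C(OC)C(C)(C)C(=O)C(C(=O)CCC)=C3OC)c1OC | intermediate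
20 | 1-{2,4-dihydroxy-6-methoxy-3,5-bis[(5-butanoyl-2,6-dihydroxy-3,3-dimethyl-4-oxocyclohexa-1,5-dien-1-yl)methyl]phenyl}butan-1-one | CCCC(=O)c1c(O)c(CC2=C(O)C(C)(C)C(=O)C(C(=O)CCC)=C2O)c(O)c(CC3=C(O)C(C)(C)C(=O)C(C(=O)CCC)=C3O)c1OC | intermediate
21 | CNP0086314.0: 1-{2,4,6-trihydroxy-3,5-bis[(5-butanoyl-2,6-dihydroxy-3,3-dimethyl-4-oxocyclohexa-1,5-dien-1-yl)methyl]phenyl}butan-1-one | CCCC(=O)C1=C(O)C(Cc2c(O)c(CC3=C(O)C(C)(C)C(=O)C(C(=O)CCC)=C3O)c(O)c(C(=O)CCC)c2O)=C(O)C(C)(C)C1=O | target

**Step count and risks**

Total step count: 12. Longest linear sequence: 10 (steps 1–7, then 10–12); steps 8 and 9 form the dienophile branch.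

Steps most likely to fail:

Step 10. Both diene termini are fully substituted and the alkyne carries a donor, so cycloaddition may be outrun by desilylation of the diene, self-condensation of the ynone or a Michael addition that does not close the ring. The fallback sets out from 3 and returns at 21, and takes ring A ready-made from 3 instead of building it. Compound 3 is C-methylated with two equivalents of MeI (NaOMe, MeOH) to butyrylfilicinic acid F1. Two equivalents of F1, one of 3 and two of aqueous formaldehyde are then condensed in dilute aqueous NaOH at 0 °C (Knoevenagel condensation followed by Michael addition at each free ring position of 3). After acidification, 21 is separated from the symmetric methylene-bis by-products.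

Step 4. Bromine may be delivered by an ionic path to the electron-rich enol ether double bonds or to the α-position of the butanoyl ketone instead of by hydrogen abstraction from the ring methyl, and a second bromination may follow. The fallback sets out from 3 and returns at 9, and introduces the one-carbon link by a Mannich reaction instead of radical substitution. Compound 3 is C-dimethylated (MeI, 2 equiv, NaOMe) to butyrylfilicinic acid F2 and O-methylated (Me2SO4, K2CO3) to the bis(methyl ether) F3. F3 is aminomethylated at its free ring CH with dimethyl(methylidene)ammonium iodide to the Mannich base F4. Ethyl chloroformate then exchanges the amine for chloride (von Braun-type cleavage) to give the chloromethyl compound F5, which takes the place of 6 in steps 5 and 6.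

Step 5. The strongly basic dianion may abstract a proton from the butanoyl α-CH2 of 6, or be alkylated at oxygen, in competition with C-alkylation. The fallback sets out from 7 and returns at 9, and replaces the dianion by a neutral silyl dienol ether. Compound 7 is converted with Me3SiOSO2CF3 and Et3N into the bis(silyloxy)diene F6. Its terminal carbon is alkylated by 6 under ZnBr2 catalysis in CH2Cl2 at −40 °C (Lewis-acid alkylation of a silyl enol ether by an ionisable allylic bromide), and aqueous work-up gives 9.

**Further compounds**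

F1 | step 10 | 2-butanoyl-3,5-dihydroxy-4,4-dimethylcyclohexa-2,5-dien-1-one (butyrylfilicinic acid) | CCCC(=O)C1=C(O)C(C)(C)C(O)=CC1=O
F2 | step 4 | 2-butanoyl-3,5-dihydroxy-4,4-dimethylcyclohexa-2,5-dien-1-one (butyrylfilicinic acid) | CCCC(=O)C1=C(O)C(C)(C)C(O)=CC1=O
F3 | step 4 | 2-butanoyl-3,5-dimethoxy-6,6-dimethylcyclohexa-2,4-dien-1-one | CCCC(=O)C1=C(OC)C=C(OC)C(C)(C)C1=O
F4 | step 4 | 2-butanoyl-4-[(dimethylamino)methyl]-3,5-dimethoxy-6,6-dimethylcyclohexa-2,4-dien-1-one | CCCC(=O)C1=C(OC)C(CN(C)C)=C(OC)C(C)(C)C1=O
F5 | step 4 | 2-butanoyl-4-(chloromethyl)-3,5-dimethoxy-6,6-dimethylcyclohexa-2,4-dien-1-one | CCCC(=O)C1=C(OC)C(CCl)=C(OC)C(C)(C)C1=O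
F6 | step 5 | 6,6-dimethyl-1,3-bis(trimethylsilyloxy)cyclohexa-1,3-diene | C[Si](C)(C)OC1=CC(O[Si](C)(C)C)=CCC1(C)C
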